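## Analysis of the target

Compound 22 is a trisubstituted tetrahydrofuran lignan whose ring is numbered O1, C2 (3,4-dimethoxyphenyl), C3 (methyl), C4 and C5 (methylene); C4 carries the exocyclic carbinol carbon C6, which bears the second 3,4-dimethoxyphenyl ring. It has four contiguous stereocentres, C2 (S), C3 (S), C4 (R) and C6 (R). On the ring the C3 methyl and the C4 side chain are cis, and the C2 aryl group is trans to both. Both benzylic C–O bonds (C2–O1 and C6–OH) sit on electron-rich rings and ionise easily under acid, so late intermediates tolerate Lewis acids only cold and briefly. The hard points are the C3/C4 cis relationship (the less stable arrangement whenever C4 can epimerise), the exocyclic centre C6 that no ring controls, and the absence of any functional handle at C5. The strategy rests on reading C5 and the C3 methyl as two one-carbon branches on neighbouring carbons of the chain C2–C3–C4–C6: with C5 taken as a methyl group, that chain is the skeleton of (2S,3S)-2,3-dimethylsuccinic acid 7, with C2 and C6 as its carboxyl carbons. The C2-symmetric diacid then supplies both ring stereocentres, and what remains is to oxidise one methyl group selectively and tie it to O1, to put one aryl group on each former carboxyl carbon, and to set C6 and C2.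

## Retrosynthetic reasoning

**22 from 21.** The last operation only releases the C6 hydroxyl from its silyl ether 21. A silyl group is chosen because the masking group must pass a hydride reduction of a lactone, which an ester at C6 would not survive, and then a cold Lewis-acid arylation.

**21 from 20 and 9.** The C2–aryl bond is cut, with lactol acetate 20 as the C2 electrophile and veratrole 9 as the nucleophile. C2 is the only ring stereocentre outside the succinic backbone, and its configuration, trans to the C3 methyl, is what attack on the less hindered face of the ionised acetal delivers. A cut at O1–C2 would need a separately made benzylic alcohol and would offer no such control. The forward step must form the bond para to a methoxy group of 9 without ionising the C6–O bond.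

**20 from 18 through 19.** Acetate 20 goes back through lactol 19 to lactone 18. This only adjusts the oxidation level at C2 so that the former carboxyl carbon becomes the electrophile of the arylation.

**18 from 16 through 17.** Removing the silyl group and oxidising C6 leads to keto lactone 16. C6 is thus set by reduction of an aryl ketone, where catalyst control is available, and the ketone is the oxidation level in which C6 arrives from the backbone. The reduction must be non-basic, because C4 in 16 is α to the ketone and cis to the C3 methyl.

**16 from 12 (key disconnection).** The O1–C5 bond is cut, C5 is returned to a methyl group and the lactone carbonyl to a primary amide, giving keto amide 12. C5 is the one ring carbon with no functional counterpart in dimethylsuccinic acid, so forming this bond by C–H functionalisation is what allows C3 and C4 to come from a C2-symmetric diacid. The nitrogen radical from 12 can reach only the hydrogens of the C5 methyl through a six-membered transition state. After iodine transfer the amide oxygen closes the ring (through 13, 14 and 15). The forward step must leave both α-carbonyl stereocentres untouched. The trans-dimethyl arrangement of 12 then appears in 16 as the cis relationship of methyl and aroyl group, because the ring now runs through the former methyl carbon.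

**12 from 10, and 10 from 8 and 9.** The amide goes back to keto acid 10 (through mixed anhydride 11). The C6–aryl bond of 10 is cut by Friedel–Crafts acylation of 9 with anhydride 8. The two carbonyl groups of 8 are equivalent, so there is no regiochemical question, and the second carboxyl group is set free for the amide.

**8 from 7, 7 from 4, 4 from 1 and 2.** Anhydride 8 is the dehydrated form of diacid 7, which is released from imide ester 4 by removing the auxiliary and the ethyl group (through 5 and 6). The central C3–C4 bond of 4 is cut into two propionate units of opposite polarity: enolate 3, derived from acyl oxazolidinone 1, and the lactate-derived triflate 2. The auxiliary fixes the configuration at the nucleophilic carbon and SN2 inversion fixes it at the electrophilic carbon, so one bond-forming step sets both backbone stereocentres. Any diastereomer can be removed at the stage of 4, before the auxiliary is cleaved.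

## Alternatives that were turned down

**Alternative 1:** [2+2] photocycloaddition, then cyclobutanol cleavage.
- Disconnection: C3–C4 plus a temporary bond between the future C3 methyl carbon and C6, so that the 3-oxabicyclo[3.2.0]heptane A1 masks the target skeleton.
- Forward key step: the aryl silyl enol ether A2, whose enol ether and vinyl group are linked through C5, O1 and C2, would be excited by triplet energy transfer from Ir[dF(CF3)ppy]2(dtbbpy)PF6. 5-exo closure of the triplet diradical forms C3–C4 and the tetrahydrofuran; collapse of the 1,4-diradical closes the cyclobutane of A1. After desilylation the cyclobutanol must be opened between C6 and the methylene carbon to leave the C3 methyl and a C6 ketone.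
- For: the cis ring fusion fixes the C3/C4 cis relationship by geometry, and the C2 aryl group can sit exo. One step makes a ring, a skeletal C–C bond and two stereocentres, which is more than the chosen key step does.
- Against: the ring opening must break the bond from C6 to a primary carbon. The competing C6–C4 cleavage gives the more stabilised secondary radical or carbanion and would destroy the bond just made. A metal-mediated β-carbon elimination could favour the primary carbon but then competes with β-hydride loss to an exocyclic alkene. The only stereocentre of A2 is at once benzylic on an electron-rich ring, allylic and ether-bound, so it is hard to make and keep enantiopure. C6 still has to be set after the fragmentation, as in the chosen route.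
- Comparison: the chosen strategy forms fewer bonds in its key step, but takes C3 and C4 from an auxiliary-controlled alkylation with a chiral-pool triflate and needs no regioselective fragmentation.

**Alternative 2:** nitrogen deletion from a 1,3-oxazinane.
- Disconnection: C2–C3, by inserting a nitrogen atom, so that the tetrahydrofuran becomes the 1,3-oxazinane A4, a cyclic N,O-aminal of a 1,3-amino alcohol and an aromatic aldehyde.
- Forward key step: an N-acyloxy-N-alkoxybenzamide reagent would convert the ring N–H into an isodiazene. Loss of N2 leaves a 1,5-diradical at C2 and C3, whose recombination contracts the ring to A3, the same compound as 21.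
- For: the C2 aryl group enters by a simple condensation, the key step comes one step before the target, and the plan is more convergent than the chosen one.
- Against: both C2 and C3 pass through planar radical centres, so the C3 configuration of A4 is not reliably transferred. The 2,3-trans/3,4-cis arrangement would depend on the conformational preferences of a short-lived diradical, and the C3/C4 cis relationship is the one it has least reason to choose. A4 is in ring–chain equilibrium with its open imine form, which cannot undergo the deletion. The amino alcohol needed already holds three stereocentres, so the step count is not lower.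
- Comparison: the chosen route never turns C3 or C4 into a reactive centre and forms C2 under control of the two substituents already fixed.

**Alternative 3:** cyclocarbonylation of a homopropargylic alcohol.
- Disconnection: C4–C5 and O1–C5, with C5 supplied by carbon monoxide. The ring is traced to the α-benzylidene lactone A5 and then to the anti homopropargylic alcohol A6.
- Forward key step: a palladium hydride from Pd(OAc)2 and 1,4-bis(diphenylphosphino)butane under CO would add across the alkyne of A6, insert CO and be captured by the hydroxyl group to give E-configured A5.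
- For: A6 is accessible with the correct C2/C3 relationship by addition of a chiral allenylmetal reagent to an aromatic aldehyde followed by an aryl–alkyne coupling. Both aryl groups are in place before the key step, which is catalytic. On convergence and on the ease of setting C2 this plan is stronger than the chosen one.
- Against: A5 has sp2 carbons at C4 and C6, so the two hardest stereocentres remain open after the key step. Adding oxygen at the benzylic β-carbon C6 and hydrogen at C4 of an α-benzylidene lactone, with control of both and with the C4 substituent cis to the methyl group, has no dependable solution, and the β-hydroxy lactone can revert by elimination. The lactone carbonyl at C5 must then be reduced to a methylene group next to an ionisable benzylic C2–O bond, which adds steps.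
- Comparison: the chosen route has the reverse profile. C3/C4 are secure from the start, C6 is a ketone that a chiral catalyst can reduce, and the lactone carbonyl carbon is used as the arylation site and does not have to be removed.

Key step: step 6

## Route

Remark: the locants O1, C2–C5 and C6 always mean the target numbering defined in the analysis; imide 1 and triflate 2 (the O-triflyl derivative of ethyl L-lactate) are taken to be purchasable as single enantiomers, 2 being used freshly distilled, and enolate 3 is assumed to be alkylated on the face opposite the benzyl group while 2 reacts with clean inversion.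

Step 1
Reactants: 1 (R)-4-benzyl-3-propanoyl-1,3-oxazolidin-2-one; 2 ethyl (S)-2-[(trifluoromethylsulfonyl)oxy]propanoate
Product: 4 ethyl (2S,3S)-4-[(R)-4-benzyl-2-oxo-1,3-oxazolidin-3-yl]-2,3-dimethyl-4-oxobutanoate, via sodium Z-enolate 3 (not isolated)
Conditions: NaN(SiMe3)2 (1.05 equiv), THF, −78 °C; then 2 (1.3 equiv), −78 → −40 °C; aq. NH4Cl; chromatography or crystallisation
Reagents that add atoms: none
Why: Auxiliary-controlled enolate alkylation with a secondary α-triflyloxy ester: NaN(SiMe3)2 gives the chelated Z-enolate 3, which attacks the triflate-bearing carbon of 2 with its face opposite the benzyl group, placing (S) at the imide α-carbon, while SN2 displacement with inversion turns the (S)-lactate centre into the (S)-configured ester α-carbon (the descriptor is unchanged because the incoming carbon ranks below the ester carbonyl, whereas the departing oxygen ranked above it). The triflate leaving group lets the displacement at a secondary carbon run at low temperature, where elimination and enolate equilibration are slow, and the C3–C4 bond and both backbone stereocentres are formed in this one step.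

Step 2
Reactants: 4 ethyl (2S,3S)-4-[(R)-4-benzyl-2-oxo-1,3-oxazolidin-3-yl]-2,3-dimethyl-4-oxobutanoate
Product: 7 (2S,3S)-2,3-dimethylbutanedioic acid, via peroxy acid half ester 5 (not isolated), via half ester acid 6 (not isolated)
Conditions: LiOH (2.5 equiv), 30% H2O2 (5 equiv), THF/H2O 3:1, 0 °C; Na2SO3; then LiOH (3 equiv), 20 °C; CH2Cl2 extraction of the auxiliary; HCl to pH 1, EtOAc
Reagents that add atoms: hydrogen peroxide, OO; lithium hydroxide, [Li+].[OH-]
Why: Hydroperoxide-mediated imide cleavage followed by ester saponification: the small, strongly nucleophilic hydroperoxide anion attacks the exocyclic carbonyl of the hindered imide to give peracid 5, sulfite reduces it to half ester 6, and hydroxide then hydrolyses the ethyl ester. Neither α-hydrogen is acidic enough to be removed by aqueous hydroxide at 0–20 °C, so the (S,S) configuration should be kept, and the auxiliary is recovered by extraction.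

Step 3
Reactants: 7 (2S,3S)-2,3-dimethylbutanedioic acid
Product: 8 (3S,4S)-3,4-dimethyloxolane-2,5-dione
Conditions: AcCl, reflux; evaporation
Reagents that add atoms: none
Why: Cyclodehydration through the mixed acetic anhydride; no base is present, so the (S,S) centres are retained and the C2-symmetric trans anhydride should result.

Step 4
Reactants: 8 (3S,4S)-3,4-dimethyloxolane-2,5-dione; 9 veratrole (1,2-dimethoxybenzene)
Product: 10 (2S,3S)-4-(3,4-dimethoxyphenyl)-2,3-dimethyl-4-oxobutanoic acid
Conditions: AlCl3 (2.5 equiv), CH2Cl2, 0 → 20 °C; ice/2 M HCl
Reagents that add atoms: none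
Why: Friedel–Crafts acylation: veratrole reacts para to a methoxy group to give the 3,4-dimethoxyphenyl ketone, and because the two carbonyl groups of 8 are related by the C2 axis either one gives the same keto acid; the low temperature is meant to limit enolisation of the AlCl3-bound ketone and ether cleavage.

Step 5
Reactants: 10 (2S,3S)-4-(3,4-dimethoxyphenyl)-2,3-dimethyl-4-oxobutanoic acid
Product: 12 (2S,3S)-4-(3,4-dimethoxyphenyl)-2,3-dimethyl-4-oxobutanamide, via mixed carbonic anhydride 11 (not isolated)
Conditions: i-BuOCOCl, N-methylmorpholine, THF, −15 °C; then NH3 (0.5 M in 1,4-dioxane), −15 → 0 °C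
Reagents that add atoms: ammonia, N
Why: Mixed carbonic anhydride amidation: activation at −15 °C with a weak amine base and immediate ammonolysis at the more electrophilic acyl carbonyl of 11 avoid conditions under which either α-centre could epimerise.

Step 6
Reactants: 12 (2S,3S)-4-(3,4-dimethoxyphenyl)-2,3-dimethyl-4-oxobutanamide
Product: 16 (3S,4R)-4-(3,4-dimethoxybenzoyl)-3-methyloxolan-2-one, via N-iodoamide 13 (not isolated), via iodomethyl amide 14 (not isolated), via iminolactone 15 (not isolated)
Conditions: PhI(OAc)2 (1.6 equiv), I2 (1.0 equiv), CH2Cl2, hν (tungsten lamp), 25 °C; then 1 M HCl, THF, 0 → 20 °C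
Reagents that add atoms: water, O
Why: PhI(OAc)2 and I2 form acetyl hypoiodite, which N-iodinates the primary amide to 13, and visible light cleaves the weak N–I bond to an amidyl radical. Through a six-membered transition state this radical reaches only the hydrogens of the methyl group on the ketone-bearing carbon (1,5-transfer); the other methyl group and both methine hydrogens would need smaller transition states and the ketone carbon bears no hydrogen, so the site selectivity is geometric. The primary radical takes iodine from I2 or from 13 to give 14, whose amide oxygen displaces iodide in a 5-exo-tet closure, the only ring formed, to give iminolactone 15; aqueous acid then hydrolyses the C=N bond to lactone 16. The closest known reaction type is the photolytic lactonisation of N-iodoamides, a Hofmann–Löffler–Freytag-type remote functionalisation. No stereocentre is created: both centres of 12 are carried over because neither becomes a radical or an enolate, and the cis relationship of methyl and aroyl group in 16 follows from the trans relationship of the two methyl groups in 12, since the ring now includes the former methyl carbon. Beyond the site of hydrogen transfer the step needs chemoselectivity for N–I homolysis over two-electron Hofmann rearrangement and over iodination of the dimethoxyarene; continuous irradiation in a non-polar solvent and the deactivating acyl group on the ring are relied on for this.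

Step 7
Reactants: 16 (3S,4R)-4-(3,4-dimethoxybenzoyl)-3-methyloxolan-2-one
Product: 17 (3S,4R)-4-[(R)-(3,4-dimethoxyphenyl)(hydroxy)methyl]-3-methyloxolan-2-one
Conditions: (S)-2-methyl-CBS-oxazaborolidine [(S)-1-methyl-3,3-diphenyltetrahydro-1H,3H-pyrrolo[1,2-c][1,3,2]oxazaborole] (0.3 equiv), BH3·SMe2 (1.0 equiv), THF, −20 °C; MeOH
Reagents that add atoms: none
Why: Corey–Bakshi–Shibata reduction: the ketone binds the catalyst boron anti to the larger aryl group and hydride is delivered from the coordinated borane to one face, which for the (S)-catalyst should give the (R)-carbinol in the same sense as for acetophenone; the medium is non-basic, so C4 should not epimerise, and the lactone is not reduced by borane at this temperature.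

Step 8
Reactants: 17 (3S,4R)-4-[(R)-(3,4-dimethoxyphenyl)(hydroxy)methyl]-3-methyloxolan-2-one
Product: 18 (3S,4R)-4-[(R)-[(tert-butyldimethylsilyl)oxy](3,4-dimethoxyphenyl)methyl]-3-methyloxolan-2-one
Conditions: t-BuMe2SiOTf, 2,6-lutidine, CH2Cl2, −78 → 0 °C
Reagents that add atoms: tert-butyldimethylsilyl trifluoromethanesulfonate, CC(C)(C)[Si](C)(C)OS(=O)(=O)C(F)(F)F
Why: Silylation of a secondary alcohol with a silyl triflate and a hindered base is fast at low temperature, which forestalls migration of the lactone onto the C6 oxygen; a silyl ether is used because, unlike an ester, it survives the hydride and Lewis-acid steps that follow.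

Step 9
Reactants: 18 (3S,4R)-4-[(R)-[(tert-butyldimethylsilyl)oxy](3,4-dimethoxyphenyl)methyl]-3-methyloxolan-2-one
Product: 19 (3S,4R)-4-[(R)-[(tert-butyldimethylsilyl)oxy](3,4-dimethoxyphenyl)methyl]-3-methyloxolan-2-ol (both anomers)
Conditions: i-Bu2AlH (1.1 equiv), CH2Cl2, −78 °C; aq. potassium sodium tartrate
Reagents that add atoms: none
Why: Partial reduction of a γ-lactone with one equivalent of i-Bu2AlH stops at the tetrahedral aluminium hemiacetal at −78 °C, which gives the lactol on work-up; the silyl ether and the aryl ethers are inert.

Step 10
Reactants: 19 (3S,4R)-4-[(R)-[(tert-butyldimethylsilyl)oxy](3,4-dimethoxyphenyl)methyl]-3-methyloxolan-2-ol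
Product: 20 (3S,4R)-4-[(R)-[(tert-butyldimethylsilyl)oxy](3,4-dimethoxyphenyl)methyl]-3-methyloxolan-2-yl acetate (both anomers)
Conditions: Ac2O, pyridine, 4-(dimethylamino)pyridine (cat.), CH2Cl2, 0 °C
Reagents that add atoms: acetic anhydride, CC(=O)OC(C)=O
Why: O-Acetylation of the lactol under nucleophilic catalysis gives an anomeric acetate that ionises more cleanly than the free lactol; the anomeric configuration is irrelevant because it is lost in the next step.

Step 11
Reactants: 20 (3S,4R)-4-[(R)-[(tert-butyldimethylsilyl)oxy](3,4-dimethoxyphenyl)methyl]-3-methyloxolan-2-yl acetate; 9 veratrole (1,2-dimethoxybenzene)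
Product: 21 tert-butyl{(R)-(3,4-dimethoxyphenyl)[(3R,4S,5S)-5-(3,4-dimethoxyphenyl)-4-methyloxolan-3-yl]methoxy}dimethylsilane
Conditions: BF3·OEt2 (1.5 equiv), 9 (3 equiv), CH2Cl2, −78 → −30 °C; aq. NaHCO3
Reagents that add atoms: none
Why: Friedel–Crafts C-arylation of an ionised cyclic acetal: BF3·OEt2 removes the anomeric acetate, and veratrole attacks the cationic C2 para to a methoxy group from the ring face opposite the cis-oriented C3 methyl and C4 side chain, which should give the 2,3-trans product; this is also expected to be the more stable C2 epimer, so any reversible ionisation of the new benzylic C2–O1 bond should lead to the same compound.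

Step 12
Reactants: 21 tert-butyl{(R)-(3,4-dimethoxyphenyl)[(3R,4S,5S)-5-(3,4-dimethoxyphenyl)-4-methyloxolan-3-yl]methoxy}dimethylsilane
Product: 22 (R)-(3,4-dimethoxyphenyl)[(3R,4S,5S)-5-(3,4-dimethoxyphenyl)-4-methyloxolan-3-yl]methanol
Conditions: Bu4NF, THF, 0 → 20 °C
Reagents that add atoms: none
Why: Fluoride-mediated desilylation; the conditions are non-acidic, so neither benzylic C–O bond should ionise and no stereocentre is affected.

## Compound list

1 | (R)-4-benzyl-3-propanoyl-1,3-oxazolidin-2-one | CCC(=O)N1[C@H](Cc2ccccc2)COC1=O | starting material
2 | ethyl (S)-2-[(trifluoromethylsulfonyl)oxy]propanoate | CCOC(=O)[C@H](C)OS(=O)(=O)C(F)(F)F | starting material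
3 | sodium (Z)-1-[(R)-4-benzyl-2-oxo-1,3-oxazolidin-3-yl]prop-1-en-1-olate | C/C=C(\O[Na])N1[C@H](Cc2ccccc2)COC1=O | intermediate
4 | ethyl (2S,3S)-4-[(R)-4-benzyl-2-oxo-1,3-oxazolidin-3-yl]-2,3-dimethyl-4-oxobutanoate | CCOC(=O)[C@@H](C)[C@H](C)C(=O)N1[C@H](Cc2ccccc2)COC1=O | intermediate
5 | (2S,3S)-4-ethoxy-2,3-dimethyl-4-oxobutaneperoxoic acid (lithium salt in the flask) | CCOC(=O)[C@@H](C)[C@H](C)C(=O)OO | intermediate
6 | (2S,3S)-4-ethoxy-2,3-dimethyl-4-oxobutanoic acid (lithium salt in the flask) | CCOC(=O)[C@@H](C)[C@H](C)C(O)=O | intermediate
7 | (2S,3S)-2,3-dimethylbutanedioic acid | OC(=O)[C@@H](C)[C@H](C)C(O)=O | intermediate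
8 | (3S,4S)-3,4-dimethyloxolane-2,5-dione (trans anhydride) | O=C1OC(=O)[C@@H](C)[C@@H]1C | intermediate
9 | veratrole (1,2-dimethoxybenzene) | COc1ccccc1OC | starting material
10 | (2S,3S)-4-(3,4-dimethoxyphenyl)-2,3-dimethyl-4-oxobutanoic acid | OC(=O)[C@@H](C)[C@H](C)C(=O)c1ccc(OC)c(OC)c1 | intermediate
11 | (2S,3S)-4-(3,4-dimethoxyphenyl)-2,3-dimethyl-4-oxobutanoic 2-methylpropyl carbonic anhydride | CC(C)COC(=O)OC(=O)[C@@H](C)[C@H](C)C(=O)c1ccc(OC)c(OC)c1 | intermediate
12 | (2S,3S)-4-(3,4-dimethoxyphenyl)-2,3-dimethyl-4-oxobutanamide | NC(=O)[C@@H](C)[C@H](C)C(=O)c1ccc(OC)c(OC)c1 | intermediate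
13 | (2S,3S)-4-(3,4-dimethoxyphenyl)-N-iodo-2,3-dimethyl-4-oxobutanamide | INC(=O)[C@@H](C)[C@H](C)C(=O)c1ccc(OC)c(OC)c1 | intermediate
14 | (2S,3S)-4-(3,4-dimethoxyphenyl)-3-(iodomethyl)-2-methyl-4-oxobutanamide | NC(=O)[C@@H](C)[C@H](CI)C(=O)c1ccc(OC)c(OC)c1 | intermediate
15 | (3S,4R)-4-(3,4-dimethoxybenzoyl)-3-methyloxolan-2-imine (hydroiodide in the flask) | N=C1OC[C@H](C(=O)c2ccc(OC)c(OC)c2)[C@@H]1C | intermediate
16 | (3S,4R)-4-(3,4-dimethoxybenzoyl)-3-methyloxolan-2-one (cis) | O=C1OC[C@H](C(=O)c2ccc(OC)c(OC)c2)[C@@H]1C | intermediate
17 | (3S,4R)-4-[(R)-(3,4-dimethoxyphenyl)(hydroxy)methyl]-3-methyloxolan-2-one | O=C1OC[C@H]([C@@H](O)c2ccc(OC)c(OC)c2)[C@@H]1C | intermediate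
18 | (3S,4R)-4-[(R)-[(tert-butyldimethylsilyl)oxy](3,4-dimethoxyphenyl)methyl]-3-methyloxolan-2-one | O=C1OC[C@H]([C@@H](O[Si](C)(C)C(C)(C)C)c2ccc(OC)c(OC)c2)[C@@H]1C | intermediate
19 | (3S,4R)-4-[(R)-[(tert-butyldimethylsilyl)oxy](3,4-dimethoxyphenyl)methyl]-3-methyloxolan-2-ol (both anomers) | OC1OC[C@H]([C@@H](O[Si](C)(C)C(C)(C)C)c2ccc(OC)c(OC)c2)[C@@H]1C | intermediate
20 | (3S,4R)-4-[(R)-[(tert-butyldimethylsilyl)oxy](3,4-dimethoxyphenyl)methyl]-3-methyloxolan-2-yl acetate (both anomers) | CC(=O)OC1OC[C@H]([C@@H](O[Si](C)(C)C(C)(C)C)c2ccc(OC)c(OC)c2)[C@@H]1C | intermediate
21 | tert-butyl{(R)-(3,4-dimethoxyphenyl)[(3R,4S,5S)-5-(3,4-dimethoxyphenyl)-4-methyloxolan-3-yl]methoxy}dimethylsilane | COc1ccc([C@H]2OC[C@H]([C@@H](O[Si](C)(C)C(C)(C)C)c3ccc(OC)c(OC)c3)[C@@H]2C)cc1OC | intermediate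
22 | (R)-(3,4-dimethoxyphenyl)[(3R,4S,5S)-5-(3,4-dimethoxyphenyl)-4-methyloxolan-3-yl]methanol | COc1ccc([C@H]2OC[C@H]([C@@H](O)c3ccc(OC)c(OC)c3)[C@@H]2C)cc1OC | target

## Step count and least certain steps

Total: 12 steps. Longest linear sequence: 12 steps (1 to 22); veratrole 9 enters twice.

**Step 6 (key step).**
- What may go wrong: two-electron Hofmann rearrangement of the primary amide by the hypervalent iodine reagent may outrun N–I homolysis. Electrophilic iodination of the dimethoxyphenyl ring may compete. Ring–chain tautomerisation of the γ-keto amide to a hydroxylactam would take substrate out of the radical pathway. Acid-mediated epimerisation at C4 during iminolactone hydrolysis would drain the cis lactone into the more stable trans isomer.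
- Fallback (the remote lactonisation is done before arene and ketone exist): it sets out from anhydride 8 and comes back at 16. Ammonia in THF at 0 °C opens 8 to (2S,3S)-4-amino-2,3-dimethyl-4-oxobutanoic acid F1. tert-Butyl 2,2,2-trichloroacetimidate with catalytic BF3·OEt2 gives tert-butyl (2S,3S)-4-amino-2,3-dimethyl-4-oxobutanoate F2. The same photochemical N-iodoamide lactonisation, now on a substrate with neither arene nor ketone, followed by dilute HCl, gives tert-butyl (3R,4S)-4-methyl-5-oxooxolane-3-carboxylate F3. CF3CO2H in CH2Cl2 releases (3R,4S)-4-methyl-5-oxooxolane-3-carboxylic acid F4, and oxalyl chloride with catalytic DMF gives (3R,4S)-4-methyl-5-oxooxolane-3-carbonyl chloride F5. AlCl3-mediated acylation of veratrole 9 at −20 °C then gives 16.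

**Step 1.**
- What may go wrong: the enolate may act as a base and eliminate triflic acid from 2 in place of substituting it. The lactate centre may be eroded by triflate exchange before the alkylation. The auxiliary and the triflate may form a mismatched pair that slows the displacement and lets O-alkylation compete.
- Fallback (one-electron enolate dimerisation in place of two-electron alkylation): it sets out from 1 and comes back at 7. Two molecules of 1 are converted with LiN(i-Pr)2 in THF at −78 °C into lithium (Z)-1-[(R)-4-benzyl-2-oxo-1,3-oxazolidin-3-yl]prop-1-en-1-olate F6, which is oxidised with anhydrous CuCl2 in DMF (−78 → 0 °C). Divalent copper removes one electron from each enolate and the two α-carbons couple, each on the face away from the benzyl group, which should give (4R,4'R)-3,3'-[(2S,3S)-2,3-dimethylbutanedioyl]bis(4-benzyl-1,3-oxazolidin-2-one) F7, freed from its diastereomers by crystallisation. LiOH/H2O2 in THF/H2O at 0 °C followed by Na2SO3 cleaves both imide groups to give 7.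

**Step 4.**
- What may go wrong: enolisation of the AlCl3-complexed aryl ketone would epimerise C4; the methyl ether para to the new ketone may be cleaved.
- Fallback (nucleophilic arylation in place of electrophilic): it sets out from 8 and comes back at 10. One equivalent of (3,4-dimethoxyphenyl)magnesium bromide is added to 8 in THF at −78 °C; the magnesium carboxylate formed on ring opening limits a second addition, and acidification gives 10. No new compound is made on this way (F0).

**Step 7.**
- What may go wrong: insufficient facial selectivity. The catalyst must tell an aryl group from a branched secondary alkyl group. A Felkin–Anh analysis with the methyl-bearing carbon C3 as the large substituent predicts the (6S) epimer, so the catalyst works against the substrate. The free hydroxy lactone may also translactonise onto the C6 oxygen if left with acid or base.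
- Fallback (substrate-controlled reduction, then inversion): it sets out from 16 and comes back at 17. NaBH4 with CeCl3·7H2O in MeOH/THF at −78 °C should favour (3S,4R)-4-[(S)-(3,4-dimethoxyphenyl)(hydroxy)methyl]-3-methyloxolan-2-one F8, which is separated from any 17. A Mitsunobu reaction (chloroacetic acid, PPh3, diisopropyl azodicarboxylate, toluene, −20 °C) inverts C6 to give (R)-(3,4-dimethoxyphenyl)[(3R,4S)-4-methyl-5-oxooxolan-3-yl]methyl chloroacetate F9. Thiourea and NaHCO3 in ethanol remove the chloroacetyl group under near-neutral conditions to give 17.

**Step 11.**
- What may go wrong: BF3·OEt2 may ionise the C6 benzylic silyl ether, whose cation is stabilised by the dimethoxyphenyl ring, leading to loss of the protecting group, elimination or arylation at C6. Facial selectivity may be lower than hoped, since a methyl group is only a moderate director.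
- Fallback (aryl–metal nucleophile and a milder Lewis acid): it sets out from lactol 19 and comes back at 21. Benzenesulfinic acid and CaCl2 in CH2Cl2 convert 19 into the anomeric sulfone (3S,4R)-4-[(R)-[(tert-butyldimethylsilyl)oxy](3,4-dimethoxyphenyl)methyl]-3-methyl-2-(phenylsulfonyl)oxolane F10. (3,4-Dimethoxyphenyl)magnesium bromide with ZnBr2 in THF at 20 °C displaces the sulfinate through the same cyclic cation, anti to the C3 methyl, to give 21.

## Further compounds

F1 | step 6 | (2S,3S)-4-amino-2,3-dimethyl-4-oxobutanoic acid | NC(=O)[C@@H](C)[C@H](C)C(O)=O
F2 | step 6 | tert-butyl (2S,3S)-4-amino-2,3-dimethyl-4-oxobutanoate | NC(=O)[C@@H](C)[C@H](C)C(=O)OC(C)(C)C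
F3 | step 6 | tert-butyl (3R,4S)-4-methyl-5-oxooxolane-3-carboxylate | O=C1OC[C@H](C(=O)OC(C)(C)C)[C@@H]1C
F4 | step 6 | (3R,4S)-4-methyl-5-oxooxolane-3-carboxylic acid | O=C1OC[C@H](C(O)=O)[C@@H]1C
F5 | step 6 | (3R,4S)-4-methyl-5-oxooxolane-3-carbonyl chloride | O=C1OC[C@H](C(Cl)=O)[C@@H]1C
F6 | step 1 | lithium (Z)-1-[(R)-4-benzyl-2-oxo-1,3-oxazolidin-3-yl]prop-1-en-1-olate | C/C=C(\O[Li])N1[C@H](Cc2ccccc2)COC1=O
F7 | step 1 | (4R,4'R)-3,3'-[(2S,3S)-2,3-dimethylbutanedioyl]bis(4-benzyl-1,3-oxazolidin-2-one) | O=C([C@@H](C)[C@H](C)C(=O)N1[C@H](Cc2ccccc2)COC1=O)N1[C@H](Cc2ccccc2)COC1=O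
F0 | step 4 | none | none
F8 | step 7 | (3S,4R)-4-[(S)-(3,4-dimethoxyphenyl)(hydroxy)methyl]-3-methyloxolan-2-one | O=C1OC[C@H]([C@H](O)c2ccc(OC)c(OC)c2)[C@@H]1C
F9 | step 7 | (R)-(3,4-dimethoxyphenyl)[(3R,4S)-4-methyl-5-oxooxolan-3-yl]methyl chloroacetate | O=C1OC[C@H]([C@@H](OC(=O)CCl)c2ccc(OC)c(OC)c2)[C@@H]1C
F10 | step 11 | (3S,4R)-4-[(R)-[(tert-butyldimethylsilyl)oxy](3,4-dimethoxyphenyl)methyl]-3-methyl-2-(phenylsulfonyl)oxolane | O=S(=O)(c1ccccc1)C1OC[C@H]([C@@H](O[Si](C)(C)C(C)(C)C)c2ccc(OC)c(OC)c2)[C@@H]1C
A1 | alternative 1 | 2-exo,6-bis(3,4-dimethoxyphenyl)-6-[(tert-butyldimethylsilyl)oxy]-3-oxabicyclo[3.2.0]heptane | COc1ccc([C@H]2OC[C@H]3[C@@H]2C[C@]3(O[Si](C)(C)C(C)(C)C)c2ccc(OC)c(OC)c2)cc1OC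
A2 | alternative 1 | (Z)-tert-butyldimethylsilyl enol ether of 1-(3,4-dimethoxyphenyl)-3-{[(S)-1-(3,4-dimethoxyphenyl)prop-2-en-1-yl]oxy}propan-1-one | COc1ccc([C@H](C=C)OC/C=C(\O[Si](C)(C)C(C)(C)C)c2ccc(OC)c(OC)c2)cc1OC
A3 | alternative 2 | tert-butyldimethylsilyl ether of the target (identical with 21) | COc1ccc([C@H]2OC[C@H]([C@@H](O[Si](C)(C)C(C)(C)C)c3ccc(OC)c(OC)c3)[C@@H]2C)cc1OC
A4 | alternative 2 | 2-(3,4-dimethoxyphenyl)-4-methyl-5-[(R)-[(tert-butyldimethylsilyl)oxy](3,4-dimethoxyphenyl)methyl]-1,3-oxazinane (C2 epimers) | COc1ccc(C2N[C@@H](C)[C@@H]([C@@H](O[Si](C)(C)C(C)(C)C)c3ccc(OC)c(OC)c3)CO2)cc1OC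
A5 | alternative 3 | (E)-3-(3,4-dimethoxybenzylidene)-5-(3,4-dimethoxyphenyl)-4-methyloxolan-2-one, 4,5-trans | COc1ccc([C@H]2OC(=O)/C(=C/c3ccc(OC)c(OC)c3)[C@@H]2C)cc1OC
A6 | alternative 3 | (1S,2S)-1,4-bis(3,4-dimethoxyphenyl)-2-methylbut-3-yn-1-ol (anti) | COc1ccc([C@H]([C@@H](C)C#Cc2ccc(OC)c(OC)c2)O)cc1OC
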